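**Retrosynthetic overview**
- C12'–C13': Weinreb ketone synthesis with an (E)-alkenyllithium made from 2-methylbut-3-yn-2-ol; the same operation frees the phenol (last step).
- C1'–C2' and C3'–CH3: syn-methylalumination of a terminal alkyne, then benzylation with an ortho-acetoxybenzyl bromide (fixes 2'E).
- C4'–C5': chiral phosphoric acid-catalysed propargylation of an enal (sets C5' as R).
- C11': a new carbene-catalysed redox amidation of 8-oxogeranyl acetate with enantioselective α-protonation (first stereocentre, R); C5'–C12' and the 6'E olefin come intact from geranyl acetate.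
- No ring is formed; the arene is bought as 4-methoxy-2-methylphenol.

Assumption: geranyl acetate, 4-methoxy-2-methylphenol, 2-methylbut-3-yn-2-ol, allenylboronic acid pinacol ester and both enantiomers of the two organocatalysts are taken as commercial; locants C1'–C15' count the side chain from the benzylic carbon.

**Step 1**
Reactants: 1 geranyl acetate
Product: 3 (2E,6E)-3,7-dimethyl-8-oxoocta-2,6-dien-1-yl acetate, via allylic alcohol 2 (not isolated)
Conditions: SeO2 (0.3 equiv), t-BuOOH (3 equiv), salicylic acid (0.1 equiv), CH2Cl2, rt, 30 h; filter; then MnO2 (15 equiv), CH2Cl2, rt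
Reagents that add atoms: tert-butyl hydroperoxide, CC(C)(C)OO (terminal oxidant); selenium dioxide, O=[Se]=O (catalytic oxygen carrier)
Why: Riley allylic oxidation (ene reaction then [2,3]-sigmatropic shift) attacks the (E)-methyl of the terminal olefin because the other olefin is deactivated by the allylic acetate, and MnO2 converges the alcohol/aldehyde mixture on the (E,E)-enal.

**Step 2**
Reactants: 3 (2E,6E)-3,7-dimethyl-8-oxoocta-2,6-dien-1-yl acetate
Product: 5 (2E,7R)-8-[methoxy(methyl)amino]-3,7-dimethyl-8-oxooct-2-en-1-yl acetate, via azabenzotriazolyl ester 4 (not isolated)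
Conditions: (5aS,10bR)-2-(pentafluorophenyl)-4,5a,6,10b-tetrahydroindeno[2,1-b][1,2,4]triazolo[4,3-d][1,4]oxazin-2-ium tetrafluoroborate (15 mol%; the mirror-image salt if the sense of induction proves opposite), HOAt (20 mol%), MeNH(OMe)·HCl (1.5 equiv), sodium pivalate (2.5 equiv), 4 Å MS, toluene, 23 °C, 24 h
Reagents that add atoms: N,O-dimethylhydroxylamine hydrochloride, CNOC.Cl
Why: Proposed new method: carbene-catalysed redox amidation in which the carbene adds to the aldehyde, the homoenolate is protonated at the β-carbon, the catalyst-bound enol is protonated at the α-carbon on the face left open by the indane wall (this sets C11' as R), and the acyl group is relayed through the HOAt ester to the amine; the closest known reaction type is the carbene-catalysed redox amidation/esterification of α-fluoro and α-chloro aldehydes with enantioselective enol protonation, not yet shown for an α-methyl, all-alkyl enal.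

**Step 3**
Reactants: 5 (2E,7R)-8-[methoxy(methyl)amino]-3,7-dimethyl-8-oxooct-2-en-1-yl acetate
Product: 6 (2R,6E)-8-hydroxy-N-methoxy-N,2,6-trimethyloct-6-enamide
Conditions: K2CO3 (0.2 equiv), MeOH, 0 °C → rt, 1 h
Reagents that add atoms: none
Why: Base-catalysed transesterification (Zemplén-type methanolysis) removes the acetate, while the amide and its α-stereocentre are inert to K2CO3/MeOH.

**Step 4**
Reactants: 6 (2R,6E)-8-hydroxy-N-methoxy-N,2,6-trimethyloct-6-enamide
Product: 7 (2R,6E)-N-methoxy-N,2,6-trimethyl-8-oxooct-6-enamide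
Conditions: MnO2 (15 equiv), CH2Cl2, rt, 3 h
Reagents that add atoms: none
Why: MnO2 allylic oxidation is selective for the primary allylic alcohol and keeps the E geometry of the enal.

**Step 5**
Reactants: 7 (2R,6E)-N-methoxy-N,2,6-trimethyl-8-oxooct-6-enamide; 8 allenylboronic acid pinacol ester
Product: 10 (2R,6E,8R)-8-hydroxy-N-methoxy-N,2,6-trimethylundec-6-en-10-ynamide, via pinacol borate ester 9 (not isolated)
Conditions: (R)-TRIP [(R)-3,3'-bis(2,4,6-triisopropylphenyl)-1,1'-binaphthyl-2,2'-diyl hydrogen phosphate] (10 mol%), 4 Å MS, toluene, −20 °C, 48 h; then aq. NaHCO3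
Reagents that add atoms: none
Why: Chiral phosphoric acid-catalysed asymmetric propargylation (SE2' allenylboration through a six-membered chair transition state held by the acid); (R)-TRIP directs attack to the Re face of the enal and gives the (R)-carbinol at C5', independent of the remote C11' centre.

**Step 6**
Reactants: 11 4-methoxy-2-methylphenol
Product: 12 2-(hydroxymethyl)-4-methoxy-6-methylphenol
Conditions: 37% aq. CH2O (4 equiv), NaOH (1.1 equiv), H2O, 0 °C → rt, 48 h; AcOH to pH 6
Reagents that add atoms: formaldehyde, C=O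
Why: Lederer–Manasse hydroxymethylation: the phenoxide reacts with formaldehyde at its only free ortho position, the para position being blocked by OMe.

**Step 7**
Reactants: 12 2-(hydroxymethyl)-4-methoxy-6-methylphenol
Product: 13 2-(bromomethyl)-4-methoxy-6-methylphenyl acetate
Conditions: AcBr (3 equiv), CH2Cl2, 0 °C → rt, 6 h
Reagents that add atoms: acetyl bromide, CC(=O)Br
Why: Acylative bromination: acetyl bromide acetylates both hydroxyls and the HBr released converts the benzylic acetate into the bromide, leaving the phenol masked as its acetate.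

**Step 8**
Reactants: 10 (2R,6E,8R)-8-hydroxy-N-methoxy-N,2,6-trimethylundec-6-en-10-ynamide; 13 2-(bromomethyl)-4-methoxy-6-methylphenyl acetate
Product: 15 2-[(2E,5R,6E,11R)-5-hydroxy-12-[methoxy(methyl)amino]-3,7,11-trimethyl-12-oxododeca-2,6-dien-1-yl]-4-methoxy-6-methylphenyl acetate, via alkenylalane 14 (not isolated)
Conditions: Me3Al (3.5 equiv), Cp2ZrCl2 (0.3 equiv), CH2Cl2, 0 °C → rt, 12 h; volatiles off; then 13 (1.3 equiv), Pd(PPh3)4 (5 mol%), THF, rt; aq. potassium sodium tartrate
Reagents that add atoms: trimethylaluminium, C[Al](C)C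
Why: Negishi zirconium-catalysed carboalumination adds CH3 and Al syn across the terminal alkyne with CH3 on the internal carbon (this fixes 2'E), and the palladium-catalysed Negishi coupling of the alkenylalane with the benzylic bromide proceeds with retention; the Weinreb amide tolerates Me3Al.

**Step 9**
Reactants: 16 2-methylbut-3-yn-2-ol
Product: 17 (E)-2-methyl-4-(tributylstannyl)but-3-en-2-ol
Conditions: Bu3SnH (1.1 equiv), AIBN (5 mol%), neat, 90 °C, 3 h
Reagents that add atoms: tributyltin hydride, CCCC[SnH](CCCC)CCCC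
Why: Radical hydrostannation of the terminal alkyne under thermodynamic control gives the (E)-β-stannane.

**Step 10**
Reactants: 15 the aryl acetate/Weinreb amide described in step 8; 17 (E)-2-methyl-4-(tributylstannyl)but-3-en-2-ol
Product: 19 (3E,6R,10E,12R,14E)-2,12-dihydroxy-16-(2-hydroxy-5-methoxy-3-methylphenyl)-2,6,10,14-tetramethylhexadeca-3,10,14-trien-5-one (target; 2'E,5'R,6'E,11'R,13'E), via dilithio alkenyl reagent 18 (not isolated)
Conditions: 17 (5 equiv), n-BuLi (10 equiv), THF, −78 → −30 °C; then 15, −78 → −20 °C; sat. aq. NH4Cl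
Reagents that add atoms: none
Why: Tin–lithium exchange gives the configurationally stable (E)-alkenyllithium, which adds once to the amide (Weinreb ketone synthesis; the chelated tetrahedral adduct prevents over-addition and α-epimerisation) while excess reagent deprotonates the C5' hydroxyl and cleaves the aryl acetate, so the quench releases the enone and the free phenol.

**Compound list**
1 | geranyl acetate | CC(C)=CCC/C(C)=C/COC(C)=O | starting material
2 | (2E,6E)-8-hydroxy-3,7-dimethylocta-2,6-dien-1-yl acetate | OC/C(C)=C/CC/C(C)=C/COC(C)=O | intermediate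
3 | (2E,6E)-3,7-dimethyl-8-oxoocta-2,6-dien-1-yl acetate | O=C/C(C)=C/CC/C(C)=C/COC(C)=O | intermediate
4 | 3H-[1,2,3]triazolo[4,5-b]pyridin-3-yl (2R,6E)-8-acetoxy-2,6-dimethyloct-6-enoate | CC(=O)OC/C=C(\C)CCC[C@@H](C)C(=O)On1nnc2cccnc21 | intermediate
5 | (2E,7R)-8-[methoxy(methyl)amino]-3,7-dimethyl-8-oxooct-2-en-1-yl acetate | CON(C)C(=O)[C@H](C)CCC/C(C)=C/COC(C)=O | intermediate
6 | (2R,6E)-8-hydroxy-N-methoxy-N,2,6-trimethyloct-6-enamide | CON(C)C(=O)[C@H](C)CCC/C(C)=C/CO | intermediate
7 | (2R,6E)-N-methoxy-N,2,6-trimethyl-8-oxooct-6-enamide | CON(C)C(=O)[C@H](C)CCC/C(C)=C/C=O | intermediate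
8 | allenylboronic acid pinacol ester | C=C=CB1OC(C)(C)C(C)(C)O1 | starting material
9 | (2R,6E,8R)-N-methoxy-N,2,6-trimethyl-8-[(4,4,5,5-tetramethyl-1,3,2-dioxaborolan-2-yl)oxy]undec-6-en-10-ynamide | CON(C)C(=O)[C@H](C)CCC/C(C)=C/[C@H](OB1OC(C)(C)C(C)(C)O1)CC#C | intermediate
10 | (2R,6E,8R)-8-hydroxy-N-methoxy-N,2,6-trimethylundec-6-en-10-ynamide | CON(C)C(=O)[C@H](C)CCC/C(C)=C/[C@H](O)CC#C | intermediate
11 | 4-methoxy-2-methylphenol | COc1ccc(O)c(C)c1 | starting material
12 | 2-(hydroxymethyl)-4-methoxy-6-methylphenol | COc1cc(C)c(O)c(CO)c1 | intermediate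
13 | 2-(bromomethyl)-4-methoxy-6-methylphenyl acetate | COc1cc(C)c(OC(C)=O)c(CBr)c1 | intermediate
14 | (E)-alkenyl(dimethyl)alane from 10: AlMe2 on C2', CH3 on C3', C5' oxygen as its dimethylaluminium alkoxide | CON(C)C(=O)[C@H](C)CCC/C(C)=C/[C@H](O[Al](C)C)C/C(C)=C/[Al](C)C | intermediate
15 | 2-[(2E,5R,6E,11R)-5-hydroxy-12-[methoxy(methyl)amino]-3,7,11-trimethyl-12-oxododeca-2,6-dien-1-yl]-4-methoxy-6-methylphenyl acetate | CON(C)C(=O)[C@H](C)CCC/C(C)=C/[C@H](O)C/C(C)=C/Cc1cc(OC)cc(C)c1OC(C)=O | intermediate
16 | 2-methylbut-3-yn-2-ol | CC(C)(O)C#C | starting material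
17 | (E)-2-methyl-4-(tributylstannyl)but-3-en-2-ol | CCCC[Sn](CCCC)(CCCC)/C=C/C(C)(C)O | intermediate
18 | lithium (E)-4-lithio-2-methylbut-3-en-2-olate | [Li]/C=C/C(C)(C)O[Li] | intermediate
19 | (3E,6R,10E,12R,14E)-2,12-dihydroxy-16-(2-hydroxy-5-methoxy-3-methylphenyl)-2,6,10,14-tetramethylhexadeca-3,10,14-trien-5-one | COc1cc(C)c(O)c(C/C=C(\C)C[C@@H](O)/C=C(\C)CCC[C@@H](C)C(=O)/C=C/C(C)(C)O)c1 | target

**Step count and risks**
Total steps: 10. Longest linear sequence: 7 (steps 1, 2, 3, 4, 5, 8, 10).

Risk 1, step 2 (the proposed new step). The methyl group and the chain on the catalyst-bound enol are similar in size, so the α-protonation may give low ee, and homoenolate annulation may compete. The fallback uses known chemistry, sets out from 3 and comes back at 5. Pinnick oxidation (NaClO2, NaH2PO4, 2-methylbut-2-ene, t-BuOH/H2O) gives (2E,6E)-8-acetoxy-2,6-dimethylocta-2,6-dienoic acid F1. Carboxylate-directed asymmetric hydrogenation with Ru(OAc)2[(R)-BINAP] (H2 4 atm, MeOH) reduces only the conjugated olefin and gives (2R,6E)-8-acetoxy-2,6-dimethyloct-6-enoic acid F2; the (R) sense is assigned by analogy with tiglic acid. EDC/HOBt coupling with N,O-dimethylhydroxylamine then gives 5.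

Risk 2, step 5. A β,β-disubstituted aliphatic enal is a less proven substrate for the phosphoric acid propargylation, so the ee may be moderate and the enal may partly isomerise to its Z form. The fallback sets out from alcohol 6 (bypassing aldehyde 7) and comes back at 10. Iridium-catalysed transfer-hydrogenative propargylation at the alcohol oxidation level uses 3-chloro-1-(trimethylsilyl)propyne and the cyclometalated π-allyl iridium C,O-benzoate catalyst made from [Ir(cod)Cl]2, SEGPHOS (the enantiomer that gives the R carbinol), 4-cyano-3-nitrobenzoic acid and allyl acetate. It gives (2R,6E,8R)-8-hydroxy-N-methoxy-N,2,6-trimethyl-11-(trimethylsilyl)undec-6-en-10-ynamide F3, which K2CO3/MeOH desilylates to 10.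

Risk 3, step 8. Excess Me3Al may ionise the allylic aluminium alkoxide at C5' or attack the amide, and the one-pot coupling may be sluggish. The fallback avoids aluminium, sets out from 10 and comes back at 15. Copper-catalysed syn-methylboration (CuCl/Xantphos, B2pin2, MeI, NaOt-Bu, THF) gives (2R,6E,8R,10E)-8-hydroxy-N-methoxy-N,2,6,10-tetramethyl-11-(4,4,5,5-tetramethyl-1,3,2-dioxaborolan-2-yl)undeca-6,10-dienamide F4. Suzuki–Miyaura coupling with 13 (Pd(dppf)Cl2, K3PO4, THF/H2O, 50 °C) then gives 15; any phenol set free by partial acetate loss is equally competent in step 10.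

**Further compounds**
F1 | step 2 | (2E,6E)-8-acetoxy-2,6-dimethylocta-2,6-dienoic acid | OC(=O)/C(C)=C/CC/C(C)=C/COC(C)=O
F2 | step 2 | (2R,6E)-8-acetoxy-2,6-dimethyloct-6-enoic acid | OC(=O)[C@H](C)CCC/C(C)=C/COC(C)=O
F3 | step 5 | (2R,6E,8R)-8-hydroxy-N-methoxy-N,2,6-trimethyl-11-(trimethylsilyl)undec-6-en-10-ynamide | CON(C)C(=O)[C@H](C)CCC/C(C)=C/[C@H](O)CC#C[Si](C)(C)C
F4 | step 8 | (2R,6E,8R,10E)-8-hydroxy-N-methoxy-N,2,6,10-tetramethyl-11-(4,4,5,5-tetramethyl-1,3,2-dioxaborolan-2-yl)undeca-6,10-dienamide | CON(C)C(=O)[C@H](C)CCC/C(C)=C/[C@H](O)C/C(C)=C/B1OC(C)(C)C(C)(C)O1
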